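Rings: A is the dihydrobenzofuran fused to the stilbene arene, B is the dihydrobenzofuran bearing the 3,5-dihydroxyphenyl group, and C is the benzofuran. All nine phenols travel as methoxymethyl (MOM) ethers, because a late Lewis-acid demethylation would risk ionising the benzylic C2–O bonds of A and B.
Cuts, in retrosynthetic order: the nine O–MOM bonds; O1–C2 and C2–C3 of B (o-quinone methide plus benzylidene ylide); C4–C5 and C3a–C7a of the benzo ring of B (alkyne plus diene); the bond from C5 of A to the stilbene alkene (Heck); C2–C3 of A (carbene C–H insertion).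
Enabling feature: the benzo ring of B is a resorcinol with oxygen on C7a and C6, and its neighbouring carbons C3a and C4 hold the two bulkiest groups, C3 of B and C3 of A. C3a–C4 is therefore read as an ynone triple bond and C7a–C7–C6–C5 as a 1-methoxy-1,3-bis(silyloxy)butadiene.
Forward order: ring A and benzofuran C are made apart and joined by a Heck reaction. The ring A ester becomes an aryl ynone, the benzo ring of B is built on the alkyne, the furan ring of B closes last, and the MOM groups then come off.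
Stereochemistry: C2 of A (R) comes from Rh2(S-PTTL)4 and C3 of A (R) from equilibration to trans. C2 and C3 of B (S,S) come from an enantiopure sulfonium ylide in a trans-selective (4+1) annulation, and the E alkene from the Heck reaction.

Key step: step 24

Abbreviations: MOM = CH2OCH3. Ar35 = 3,5-bis(methoxymethoxy)phenyl. BFV = (E)-2-{6-(methoxymethoxy)-2-[4-(methoxymethoxy)phenyl]-3-(Ar35)-1-benzofuran-4-yl}ethenyl. RA = (2R,3R)-5-BFV-2-[4-(methoxymethoxy)phenyl]-2,3-dihydro-1-benzofuran-3-yl (trans).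
Assumption: Rh2(S-PTTL)4 is taken to give the (2R)-cis ester, as with closely related 5-bromoaryldiazoacetates. The (1R,4R,5R)-sulfide is taken to deliver (2S) in ring B by analogy with the facial sense of its benzylidene transfer to aldehydes. Both reagents also exist in the mirror-image form.

Step 1
Reactants: 1 4-hydroxybenzaldehyde
Product: 2 4-(methoxymethoxy)benzaldehyde
Conditions: MOMCl, iPr2NEt, CH2Cl2, 0 °C to rt
Reagents that add atoms: chloromethyl methyl ether, COCCl
Why: O-alkylation of the acidic phenol with an α-chloro ether (acetal protection) is fast under amine base, and the MOM ether tolerates every basic, reductive and palladium-mediated step that follows.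

Step 2
Reactants: 2 4-(methoxymethoxy)benzaldehyde
Product: 3 [4-(methoxymethoxy)phenyl]methanol
Conditions: NaBH4, MeOH, 0 °C
Reagents that add atoms: none
Why: Borohydride reduction of an aromatic aldehyde is clean and leaves the acetal untouched.

Step 3
Reactants: 3 [4-(methoxymethoxy)phenyl]methanol
Product: 4 1-(bromomethyl)-4-(methoxymethoxy)benzene
Conditions: CBr4, PPh3, CH2Cl2, 0 °C
Reagents that add atoms: carbon tetrabromide, BrC(Br)(Br)Br
Why: The Appel reaction converts the electron-rich benzylic alcohol into the bromide under neutral conditions, so no acid reaches the MOM acetal.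

Step 4
Reactants: 5 2-hydroxyphenylacetic acid
Product: 6 methyl 2-(2-hydroxyphenyl)acetate
Conditions: MeOH, cat. H2SO4, reflux
Reagents that add atoms: methanol, CO
Why: This is a Fischer esterification, and the excess methanol also opens any benzofuran-2-one lactone that forms on the way.

Step 5
Reactants: 6 methyl 2-(2-hydroxyphenyl)acetate
Product: 7 methyl 2-(5-bromo-2-hydroxyphenyl)acetate
Conditions: NBS, MeCN, −10 °C to rt
Reagents that add atoms: N-bromosuccinimide, O=C1CCC(=O)N1Br
Why: In this electrophilic aromatic bromination the hydroxyl group directs to its free para position (C5), which later becomes C5 of ring A.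

Step 6
Reactants: 7 methyl 2-(5-bromo-2-hydroxyphenyl)acetate; 4 1-(bromomethyl)-4-(methoxymethoxy)benzene
Product: 8 methyl 2-{5-bromo-2-[4-(methoxymethoxy)benzyloxy]phenyl}acetate
Conditions: K2CO3, DMF, rt
Reagents that add atoms: none
Why: In this Williamson ether synthesis carbonate deprotonates only the phenol, and the activated benzylic bromide alkylates oxygen.

Step 7
Reactants: 8 methyl 2-{5-bromo-2-[4-(methoxymethoxy)benzyloxy]phenyl}acetate
Product: 9 methyl 2-{5-bromo-2-[4-(methoxymethoxy)benzyloxy]phenyl}-2-diazoacetate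
Conditions: 4-AcNHC6H4SO2N3, DBU, MeCN, 0 °C to rt
Reagents that add atoms: 4-acetamidobenzenesulfonyl azide, CC(=O)Nc1ccc(cc1)S(=O)(=O)N=[N+]=[N-]
Why: Regitz diazo transfer to an arylacetate enolate is the standard entry to aryldiazoacetates.

Step 8
Reactants: 9 methyl 2-{5-bromo-2-[4-(methoxymethoxy)benzyloxy]phenyl}-2-diazoacetate
Product: 10 methyl (2R,3S)-5-bromo-2-[4-(methoxymethoxy)phenyl]-2,3-dihydro-1-benzofuran-3-carboxylate (cis)
Conditions: Rh2(S-PTTL)4 (1 mol %), toluene, −60 °C
Reagents that add atoms: none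
Why: Intramolecular 1,5-C–H insertion of the donor/acceptor rhodium carbene into the electron-rich benzylic ether C–H bond closes ring A (C2–C3); the concerted transition state gives the cis ester, and the chiral carboxylate pocket picks one of the two enantiotopic benzylic hydrogens, which sets C2 as R (C3 is S at this stage).

Step 9
Reactants: 10 methyl (2R,3S)-5-bromo-2-[4-(methoxymethoxy)phenyl]-2,3-dihydro-1-benzofuran-3-carboxylate
Product: 11 methyl (2R,3R)-5-bromo-2-[4-(methoxymethoxy)phenyl]-2,3-dihydro-1-benzofuran-3-carboxylate (trans)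
Conditions: NaOMe (0.3 equiv), MeOH–THF, rt
Reagents that add atoms: none
Why: Enolate-mediated epimerisation exchanges only the ester α-hydrogen at C3, so the ring settles in the less strained trans arrangement (3R) while C2, which has no acidic hydrogen, keeps the configuration set in step 8.

Step 10
Reactants: 12 1-bromo-3,5-dimethoxybenzene
Product: 13 1-bromo-2-iodo-3,5-dimethoxybenzene
Conditions: NIS, MeCN, rt
Reagents that add atoms: N-iodosuccinimide, O=C1CCC(=O)N1I
Why: Electrophilic iodination goes to the position ortho to one methoxy group and para to the other, not to the more crowded site between the two methoxy groups.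

Step 11
Reactants: 13 1-bromo-2-iodo-3,5-dimethoxybenzene; 14 4-ethynylanisole
Product: 15 1-bromo-3,5-dimethoxy-2-[(4-methoxyphenyl)ethynyl]benzene
Conditions: PdCl2(PPh3)2, CuI, Et3N–THF, 50 °C
Reagents that add atoms: none
Why: In this Sonogashira coupling zerovalent palladium inserts into the C–I bond far faster than into the C–Br bond, so the bromide is kept for step 16.

Step 12
Reactants: 15 1-bromo-3,5-dimethoxy-2-[(4-methoxyphenyl)ethynyl]benzene
Product: 16 4-bromo-3-iodo-6-methoxy-2-(4-methoxyphenyl)-1-benzofuran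
Conditions: I2, CH2Cl2, rt
Reagents that add atoms: iodine, II
Why: In this electrophilic iodocyclisation of a 2-alkynylanisole the ortho methoxy oxygen attacks the iodonium-activated, anisyl-stabilised alkyne carbon in a 5-endo-dig closure, and iodide removes the methyl group.

Step 13
Reactants: 16 4-bromo-3-iodo-6-methoxy-2-(4-methoxyphenyl)-1-benzofuran; 17 3,5-dimethoxyphenylboronic acid
Product: 18 4-bromo-3-(3,5-dimethoxyphenyl)-6-methoxy-2-(4-methoxyphenyl)-1-benzofuran
Conditions: Pd(PPh3)4, K2CO3, 1,4-dioxane–H2O, 80 °C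
Reagents that add atoms: none
Why: This Suzuki–Miyaura coupling is chemoselective for the C3–I bond over the C4–Br bond when about one equivalent of boronic acid is used.

Step 14
Reactants: 18 4-bromo-3-(3,5-dimethoxyphenyl)-6-methoxy-2-(4-methoxyphenyl)-1-benzofuran
Product: 19 5-[4-bromo-6-hydroxy-2-(4-hydroxyphenyl)-1-benzofuran-3-yl]benzene-1,3-diol
Conditions: BBr3, CH2Cl2, −78 °C to rt; then H2O
Reagents that add atoms: none
Why: BBr3 cleavage of aryl methyl ethers is carried out here on a fully aromatic benzofuran that has neither an alkene nor a benzylic C–O bond, so no such Lewis acid is needed late in the route.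

Step 15
Reactants: 19 5-[4-bromo-6-hydroxy-2-(4-hydroxyphenyl)-1-benzofuran-3-yl]benzene-1,3-diol
Product: 20 4-bromo-6-(methoxymethoxy)-2-[4-(methoxymethoxy)phenyl]-3-(Ar35)-1-benzofuran
Conditions: MOMCl (6 equiv), iPr2NEt, DMF, 0 °C to rt
Reagents that add atoms: chloromethyl methyl ether, COCCl
Why: Exhaustive O-alkylation (acetal protection) of four unhindered phenols brings fragment C into the same protecting-group series as the rest of the molecule.

Step 16
Reactants: 20 4-bromo-6-(methoxymethoxy)-2-[4-(methoxymethoxy)phenyl]-3-(Ar35)-1-benzofuran; 21 4,4,5,5-tetramethyl-2-vinyl-1,3,2-dioxaborolane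
Product: 22 4-ethenyl-6-(methoxymethoxy)-2-[4-(methoxymethoxy)phenyl]-3-(Ar35)-1-benzofuran
Conditions: Pd(OAc)2, SPhos, K3PO4, 1,4-dioxane–H2O, 80 °C
Reagents that add atoms: none
Why: In this Suzuki–Miyaura vinylation the bulky biarylphosphine allows oxidative addition at the peri-hindered C4–Br bond, and the small vinyl group transfers easily.

Step 17
Reactants: 11 methyl (2R,3R)-5-bromo-2-[4-(methoxymethoxy)phenyl]-2,3-dihydro-1-benzofuran-3-carboxylate; 22 4-ethenyl-6-(methoxymethoxy)-2-[4-(methoxymethoxy)phenyl]-3-(Ar35)-1-benzofuran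
Product: 23 methyl (2R,3R)-5-BFV-2-[4-(methoxymethoxy)phenyl]-2,3-dihydro-1-benzofuran-3-carboxylate
Conditions: Pd(OAc)2, P(o-tol)3, Et3N, DMF, 100 °C
Reagents that add atoms: none
Why: In this Mizoroki–Heck reaction zerovalent palladium inserts into the unhindered C5–Br bond of 11, syn carbopalladation at the terminal vinyl carbon of 22 and syn β-hydride elimination give the E stilbene, and the trans ester is safe under amine base because it is the thermodynamic epimer.

Step 18
Reactants: 23 methyl (2R,3R)-5-BFV-2-[4-(methoxymethoxy)phenyl]-2,3-dihydro-1-benzofuran-3-carboxylate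
Product: 25 (2R,3R)-3-ethynyl-5-BFV-2-[4-(methoxymethoxy)phenyl]-2,3-dihydro-1-benzofuran (RA–C≡CH), via ring A 3-carbaldehyde 24 (not isolated)
Conditions: iBu2AlH (1.1 equiv), CH2Cl2, −78 °C; then MeOH, K2CO3, dimethyl (1-diazo-2-oxopropyl)phosphonate, −78 °C to rt
Reagents that add atoms: dimethyl (1-diazo-2-oxopropyl)phosphonate, COP(=O)(OC)C(=[N+]=[N-])C(C)=O
Why: Partial reduction to the aluminium hemiacetal, release of aldehyde 24 by methanol and Ohira–Bestmann (Seyferth–Gilbert) homologation in the same flask form a known ester-to-alkyne sequence, and any enolisation of 24 under K2CO3 returns the favoured trans isomer, so C3 stays R.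

Step 19
Reactants: 26 3,5-dihydroxybenzaldehyde
Product: 27 3,5-bis(methoxymethoxy)benzaldehyde
Conditions: MOMCl, iPr2NEt, CH2Cl2–DMF, 0 °C to rt
Reagents that add atoms: chloromethyl methyl ether, COCCl
Why: Acetal protection of both phenols by O-alkylation gives the aryl building block in the MOM series.

Step 20
Reactants: 25 RA–C≡CH; 27 3,5-bis(methoxymethoxy)benzaldehyde
Product: 28 1-(Ar35)-3-RA-prop-2-yn-1-ol (both carbinol epimers)
Conditions: n-BuLi (1.0 equiv), THF, −78 °C; then 27
Reagents that add atoms: none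
Why: This is the 1,2-addition of a lithium acetylide to an aromatic aldehyde; one equivalent of base at −78 °C removes only the alkyne hydrogen, and this entry avoids leaving the base-sensitive ynone in contact with amine, copper and phosphine as an acylative Sonogashira coupling would (the new carbinol centre is erased in step 21).

Step 21
Reactants: 28 1-(Ar35)-3-RA-prop-2-yn-1-ol
Product: 29 1-(Ar35)-3-RA-prop-2-yn-1-one (ynone)
Conditions: MnO2, CH2Cl2, rt
Reagents that add atoms: none
Why: MnO2 oxidation of a doubly activated (propargylic and benzylic) alcohol runs under neutral heterogeneous conditions, so the acidic hydrogen at C3 of ring A is not disturbed.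

Step 22
Reactants: 30 methyl acetoacetate
Product: 31 methyl 3-(trimethylsilyloxy)but-2-enoate (either geometry serves)
Conditions: Me3SiCl, Et3N, hexane, rt
Reagents that add atoms: chlorotrimethylsilane, C[Si](C)(C)Cl
Why: Soft enolisation and O-silylation of the β-keto ester give the silyl enol ether.

Step 23
Reactants: 31 methyl 3-(trimethylsilyloxy)but-2-enoate
Product: 32 1-methoxy-1,3-bis(trimethylsilyloxy)buta-1,3-diene (drawn 1Z; either ketene acetal geometry reacts alike)
Conditions: LiN(iPr)2, THF, −78 °C; then Me3SiCl, −78 to 0 °C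
Reagents that add atoms: chlorotrimethylsilane, C[Si](C)(C)Cl
Why: Kinetic γ-deprotonation gives the extended ester enolate, and O-silylation at the ester oxygen gives the bis(silyloxy)diene (silyl ketene acetal formation).

Step 24
Reactants: 29 1-(Ar35)-3-RA-prop-2-yn-1-one; 32 1-methoxy-1,3-bis(trimethylsilyloxy)buta-1,3-diene
Product: 34 (2,4-dihydroxy-6-RA-phenyl)(Ar35)methanone, via cyclohexa-1,4-diene cycloadduct 33 (not isolated)
Conditions: 32 (4 equiv), toluene, 110 °C (sealed tube); then NH4F, MeOH, rt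
Reagents that add atoms: none
Why: The electron-rich diene 32 and the electron-poor alkyne of 29 combine in a polarised, asynchronous, normal-electron-demand (4+2) cycloaddition in which bonding between the unsubstituted CH2 terminus and the ynone β-carbon (the one that carries C3 of ring A) runs ahead of bonding between the ketene acetal carbon and the α-carbon; this forms C4–C5 and C3a–C7a and closes the six-membered carbocycle of B in one (4+2) event to give 33. Fluoride then frees the mixed silyl methyl ketal, which expels methanol, and enolisation of the dienone gives the resorcinol 34. The closest known reaction type is the Diels–Alder benzannulation of 1-alkoxy-1,3-bis(silyloxy)butadienes with alkynones and alkynoates to 6-substituted 2,4-dihydroxyaryl ketones and esters. No stereocentre is created: C2 and C3 of ring A are spectators, and the base-free medium leaves the acidic C3–H alone until the alkyne has become an arene. The selectivity needed is regiochemical, since the ketene acetal oxygen must end ortho to the aroyl carbon (future O1 on C7a) and the enol ether oxygen para to it (future 6-OH); the matched polarisation of the two partners secures this, while the unactivated stilbene alkene does not compete. Because an alkyne is linear, the bond from C3 of A to C4 of B, later flanked by two ortho substituents, is already in place before any crowding exists.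

Step 25
Reactants: 34 (2,4-dihydroxy-6-RA-phenyl)(Ar35)methanone
Product: 35 [2-hydroxy-4-(methoxymethoxy)-6-RA-phenyl](Ar35)methanone
Conditions: MOMCl (1.05 equiv), iPr2NEt, CH2Cl2, 0 °C
Reagents that add atoms: chloromethyl methyl ether, COCCl
Why: In this selective O-alkylation the 4-OH, para to the carbonyl, is the more acidic and accessible phenol, whereas the 2-OH is hydrogen-bonded to the ketone and flanked by the aroyl group, which is the usual basis for mono-protection of 2,4-dihydroxyaryl ketones.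

Step 26
Reactants: 35 [2-hydroxy-4-(methoxymethoxy)-6-RA-phenyl](Ar35)methanone
Product: 36 2-[(Ar35)(hydroxy)methyl]-5-(methoxymethoxy)-3-RA-phenol (both carbinol epimers)
Conditions: NaBH4, THF–MeOH, 0 °C to rt
Reagents that add atoms: none
Why: In this borohydride reduction of a 2-hydroxybenzophenone to the 2-hydroxybenzhydrol the small hydride reaches the twisted carbonyl group, and the new carbinol centre does not matter because it becomes planar in step 29.

Step 27
Reactants: 36 2-[(Ar35)(hydroxy)methyl]-5-(methoxymethoxy)-3-RA-phenol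
Product: 37 2-[(Ar35)(4-methylphenylsulfonyl)methyl]-5-(methoxymethoxy)-3-RA-phenol (both epimers)
Conditions: 4-MeC6H4SO2H, 4 Å molecular sieves, CH2Cl2, rt
Reagents that add atoms: 4-methylbenzenesulfinic acid, Cc1ccc(cc1)S(=O)O
Why: In this SN1-type substitution the ortho-hydroxy, para-alkoxy benzhydrol ionises under the weak acidity of the sulfinic acid itself, and capture at sulfur gives the storable sulfone, the standard precursor of aryl-substituted o-quinone methides, at an acidity that aryl MOM ethers withstand.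

Step 28
Reactants: 38 (1R,4R,5R)-4,7,7-trimethyl-6-thiabicyclo[3.2.1]octane (isothiocineole); 4 1-(bromomethyl)-4-(methoxymethoxy)benzene
Product: 39 (1R,4R,5R)-6-[4-(methoxymethoxy)benzyl]-4,7,7-trimethyl-6-thioniabicyclo[3.2.1]octane trifluoromethanesulfonate
Conditions: LiOSO2CF3, CH2Cl2–H2O, rt
Reagents that add atoms: lithium trifluoromethanesulfonate, [Li+].[O-]S(=O)(=O)C(F)(F)F
Why: S-alkylation of the sulfide by an activated benzylic bromide with exchange to the non-nucleophilic triflate is the usual preparation of benzylsulfonium salts of this sulfide, which should alkylate on its less hindered lone pair.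

Step 29
Reactants: 37 2-[(Ar35)(4-methylphenylsulfonyl)methyl]-5-(methoxymethoxy)-3-RA-phenol; 39 sulfonium triflate
Product: 41 nona-MOM ether of the target (ring A 2R,3R; ring B 2S,3S), via o-quinone methide 40 (not isolated)
Conditions: 39 (2 equiv), Cs2CO3 (4 equiv), MeCN–CH2Cl2, −20 °C to rt
Reagents that add atoms: none
Why: Proposed new method: base-induced loss of sulfinate from 37 gives o-quinone methide 40 with its aryl group turned away from ring A, the ylide formed from 39 adds through carbon to the exocyclic methine (C2–C3 bond) with rearomatisation, and the phenoxide then displaces the sulfide from the benzylic carbon in a 5-exo-tet SN2 closure (O1–C2 bond); the closest known reaction type is the trans-selective (4+1) annulation of o-quinone methides released from 2-(sulfonylmethyl)phenols with carbonyl-stabilised sulfonium ylides, and what is new is the enantiopure semi-stabilised benzylidene ylide, whose single exposed face (as in its epoxidations and aziridinations) should fix C2 as S after the inversion, while the anti approach of the two aryl groups should place C3 trans to it (S).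

Step 30
Reactants: 41 nona-MOM ether of the target
Product: 43 CNP0135983.1 (target), via nonakis(trimethylsilyl) ether 42 (not isolated)
Conditions: Me3SiOSO2CF3, 2,2'-bipyridyl, MeCN, 0 °C to rt; then H2O
Reagents that add atoms: trimethylsilyl trifluoromethanesulfonate, C[Si](C)(C)OS(=O)(=O)C(F)(F)F (its silyl groups stand in 42 only)
Why: In this silylative cleavage of aromatic MOM ethers the silyl triflate–bipyridyl complex turns each ArO–CH2OMe into ArO–SiMe3 and a pyridinium salt in a weakly basic medium and water then frees the phenols, so neither a strong Lewis acid nor a free Brønsted acid meets the stilbene or the benzylic C2–O bonds of rings A and B.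

Compound list
1 | 4-hydroxybenzaldehyde | O=Cc1ccc(O)cc1 | starting material
2 | 4-(methoxymethoxy)benzaldehyde | COCOc1ccc(C=O)cc1 | intermediate
3 | [4-(methoxymethoxy)phenyl]methanol | COCOc1ccc(CO)cc1 | intermediate
4 | 1-(bromomethyl)-4-(methoxymethoxy)benzene | COCOc1ccc(CBr)cc1 | intermediate
5 | 2-hydroxyphenylacetic acid | OC(=O)Cc1ccccc1O | starting material
6 | methyl 2-(2-hydroxyphenyl)acetate | COC(=O)Cc1ccccc1O | intermediate
7 | methyl 2-(5-bromo-2-hydroxyphenyl)acetate | COC(=O)Cc1cc(Br)ccc1O | intermediate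
8 | methyl 2-{5-bromo-2-[4-(methoxymethoxy)benzyloxy]phenyl}acetate | COC(=O)Cc1cc(Br)ccc1OCc1ccc(OCOC)cc1 | intermediate
9 | methyl 2-{5-bromo-2-[4-(methoxymethoxy)benzyloxy]phenyl}-2-diazoacetate | COC(=O)C(=[N+]=[N-])c1cc(Br)ccc1OCc1ccc(OCOC)cc1 | intermediate
10 | methyl (2R,3S)-5-bromo-2-[4-(methoxymethoxy)phenyl]-2,3-dihydro-1-benzofuran-3-carboxylate (cis) | Brc1ccc2c(c1)[C@H](C(=O)OC)[C@H](c1ccc(OCOC)cc1)O2 | intermediate
11 | methyl (2R,3R)-5-bromo-2-[4-(methoxymethoxy)phenyl]-2,3-dihydro-1-benzofuran-3-carboxylate (trans) | Brc1ccc2c(c1)[C@@H](C(=O)OC)[C@H](c1ccc(OCOC)cc1)O2 | intermediate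
12 | 1-bromo-3,5-dimethoxybenzene | COc1cc(Br)cc(OC)c1 | starting material
13 | 1-bromo-2-iodo-3,5-dimethoxybenzene | COc1cc(OC)c(I)c(Br)c1 | intermediate
14 | 4-ethynylanisole | C#Cc1ccc(OC)cc1 | starting material
15 | 1-bromo-3,5-dimethoxy-2-[(4-methoxyphenyl)ethynyl]benzene | COc1ccc(C#Cc2c(Br)cc(OC)cc2OC)cc1 | intermediate
16 | 4-bromo-3-iodo-6-methoxy-2-(4-methoxyphenyl)-1-benzofuran | COc1ccc(-c2oc3cc(OC)cc(Br)c3c2I)cc1 | intermediate
17 | 3,5-dimethoxyphenylboronic acid | COc1cc(OC)cc(B(O)O)c1 | starting material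
18 | 4-bromo-3-(3,5-dimethoxyphenyl)-6-methoxy-2-(4-methoxyphenyl)-1-benzofuran | COc1ccc(-c2oc3cc(OC)cc(Br)c3c2-c2cc(OC)cc(OC)c2)cc1 | intermediate
19 | 5-[4-bromo-6-hydroxy-2-(4-hydroxyphenyl)-1-benzofuran-3-yl]benzene-1,3-diol | Oc1ccc(-c2oc3cc(O)cc(Br)c3c2-c2cc(O)cc(O)c2)cc1 | intermediate
20 | 4-bromo-6-(methoxymethoxy)-2-[4-(methoxymethoxy)phenyl]-3-[3,5-bis(methoxymethoxy)phenyl]-1-benzofuran | COCOc1ccc(-c2oc3cc(OCOC)cc(Br)c3c2-c2cc(OCOC)cc(OCOC)c2)cc1 | intermediate
21 | 4,4,5,5-tetramethyl-2-vinyl-1,3,2-dioxaborolane | C=CB1OC(C)(C)C(C)(C)O1 | starting material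
22 | 4-ethenyl-6-(methoxymethoxy)-2-[4-(methoxymethoxy)phenyl]-3-[3,5-bis(methoxymethoxy)phenyl]-1-benzofuran | COCOc1ccc(-c2oc3cc(OCOC)cc(C=C)c3c2-c2cc(OCOC)cc(OCOC)c2)cc1 | intermediate
23 | methyl (2R,3R)-5-BFV-2-[4-(methoxymethoxy)phenyl]-2,3-dihydro-1-benzofuran-3-carboxylate | COCOc1ccc(-c2oc3cc(OCOC)cc(/C=C/c4ccc5c(c4)[C@@H](C(=O)OC)[C@H](c4ccc(OCOC)cc4)O5)c3c2-c2cc(OCOC)cc(OCOC)c2)cc1 | intermediate
24 | (2R,3R)-5-BFV-2-[4-(methoxymethoxy)phenyl]-2,3-dihydro-1-benzofuran-3-carbaldehyde (RA–CHO) | COCOc1ccc(-c2oc3cc(OCOC)cc(/C=C/c4ccc5c(c4)[C@@H](C=O)[C@H](c4ccc(OCOC)cc4)O5)c3c2-c2cc(OCOC)cc(OCOC)c2)cc1 | intermediate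
25 | (2R,3R)-3-ethynyl-5-BFV-2-[4-(methoxymethoxy)phenyl]-2,3-dihydro-1-benzofuran (RA–C≡CH) | COCOc1ccc(-c2oc3cc(OCOC)cc(/C=C/c4ccc5c(c4)[C@@H](C#C)[C@H](c4ccc(OCOC)cc4)O5)c3c2-c2cc(OCOC)cc(OCOC)c2)cc1 | intermediate
26 | 3,5-dihydroxybenzaldehyde | O=Cc1cc(O)cc(O)c1 | starting material
27 | 3,5-bis(methoxymethoxy)benzaldehyde | COCOc1cc(C=O)cc(OCOC)c1 | intermediate
28 | 1-[3,5-bis(methoxymethoxy)phenyl]-3-RA-prop-2-yn-1-ol (carbinol epimers) | COCOc1ccc(-c2oc3cc(OCOC)cc(/C=C/c4ccc5c(c4)[C@@H](C#CC(O)c4cc(OCOC)cc(OCOC)c4)[C@H](c4ccc(OCOC)cc4)O5)c3c2-c2cc(OCOC)cc(OCOC)c2)cc1 | intermediate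
29 | 1-[3,5-bis(methoxymethoxy)phenyl]-3-RA-prop-2-yn-1-one | COCOc1ccc(-c2oc3cc(OCOC)cc(/C=C/c4ccc5c(c4)[C@@H](C#CC(=O)c4cc(OCOC)cc(OCOC)c4)[C@H](c4ccc(OCOC)cc4)O5)c3c2-c2cc(OCOC)cc(OCOC)c2)cc1 | intermediate
30 | methyl acetoacetate | COC(=O)CC(C)=O | starting material
31 | methyl 3-(trimethylsilyloxy)but-2-enoate | COC(=O)C=C(C)O[Si](C)(C)C | intermediate
32 | (1Z)-1-methoxy-1,3-bis(trimethylsilyloxy)buta-1,3-diene | CO/C(O[Si](C)(C)C)=C/C(=C)O[Si](C)(C)C | intermediate
33 | [6-methoxy-2-RA-4,6-bis(trimethylsilyloxy)cyclohexa-1,4-dien-1-yl][3,5-bis(methoxymethoxy)phenyl]methanone (ketal carbon undefined) | COCOc1ccc(-c2oc3cc(OCOC)cc(/C=C/c4ccc5c(c4)[C@@H](C4=C(C(=O)c6cc(OCOC)cc(OCOC)c6)C(OC)(O[Si](C)(C)C)C=C(O[Si](C)(C)C)C4)[C@H](c4ccc(OCOC)cc4)O5)c3c2-c2cc(OCOC)cc(OCOC)c2)cc1 | intermediate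
34 | (2,4-dihydroxy-6-RA-phenyl)[3,5-bis(methoxymethoxy)phenyl]methanone | COCOc1ccc(-c2oc3cc(OCOC)cc(/C=C/c4ccc5c(c4)[C@@H](c4cc(O)cc(O)c4C(=O)c4cc(OCOC)cc(OCOC)c4)[C@H](c4ccc(OCOC)cc4)O5)c3c2-c2cc(OCOC)cc(OCOC)c2)cc1 | intermediate
35 | [2-hydroxy-4-(methoxymethoxy)-6-RA-phenyl][3,5-bis(methoxymethoxy)phenyl]methanone | COCOc1ccc(-c2oc3cc(OCOC)cc(/C=C/c4ccc5c(c4)[C@@H](c4cc(OCOC)cc(O)c4C(=O)c4cc(OCOC)cc(OCOC)c4)[C@H](c4ccc(OCOC)cc4)O5)c3c2-c2cc(OCOC)cc(OCOC)c2)cc1 | intermediate
36 | 2-{[3,5-bis(methoxymethoxy)phenyl](hydroxy)methyl}-5-(methoxymethoxy)-3-RA-phenol (carbinol epimers) | COCOc1ccc(-c2oc3cc(OCOC)cc(/C=C/c4ccc5c(c4)[C@@H](c4cc(OCOC)cc(O)c4C(O)c4cc(OCOC)cc(OCOC)c4)[C@H](c4ccc(OCOC)cc4)O5)c3c2-c2cc(OCOC)cc(OCOC)c2)cc1 | intermediate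
37 | 2-{[3,5-bis(methoxymethoxy)phenyl](4-methylphenylsulfonyl)methyl}-5-(methoxymethoxy)-3-RA-phenol (epimers) | COCOc1ccc(-c2oc3cc(OCOC)cc(/C=C/c4ccc5c(c4)[C@@H](c4cc(OCOC)cc(O)c4C(c4cc(OCOC)cc(OCOC)c4)S(=O)(=O)c4ccc(C)cc4)[C@H](c4ccc(OCOC)cc4)O5)c3c2-c2cc(OCOC)cc(OCOC)c2)cc1 | intermediate
38 | (1R,4R,5R)-4,7,7-trimethyl-6-thiabicyclo[3.2.1]octane (isothiocineole) | C[C@@H]1CC[C@@H]2C[C@H]1SC2(C)C | starting material
39 | (1R,4R,5R)-6-[4-(methoxymethoxy)benzyl]-4,7,7-trimethyl-6-thioniabicyclo[3.2.1]octane trifluoromethanesulfonate (one epimer at sulfur expected) | C[C@@H]1CC[C@@H]2C[C@H]1[S+](Cc1ccc(OCOC)cc1)C2(C)C.[O-]S(=O)(=O)C(F)(F)F | intermediate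
40 | (6Z)-6-[3,5-bis(methoxymethoxy)benzylidene]-3-(methoxymethoxy)-5-RA-cyclohexa-2,4-dien-1-one (o-quinone methide) | COCOc1ccc(-c2oc3cc(OCOC)cc(/C=C/c4ccc5c(c4)[C@@H](C4=CC(OCOC)=CC(=O)/C4=C\c4cc(OCOC)cc(OCOC)c4)[C@H](c4ccc(OCOC)cc4)O5)c3c2-c2cc(OCOC)cc(OCOC)c2)cc1 | intermediate
41 | nona-MOM ether of the target: RA attached to C4 of (2S,3S)-6-(methoxymethoxy)-2-[4-(methoxymethoxy)phenyl]-3-[3,5-bis(methoxymethoxy)phenyl]-2,3-dihydro-1-benzofuran | COCOc1ccc(-c2oc3cc(OCOC)cc(/C=C/c4ccc5c(c4)[C@@H](c4cc(OCOC)cc6c4[C@H](c4cc(OCOC)cc(OCOC)c4)[C@@H](c4ccc(OCOC)cc4)O6)[C@H](c4ccc(OCOC)cc4)O5)c3c2-c2cc(OCOC)cc(OCOC)c2)cc1 | intermediate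
42 | nonakis(trimethylsilyl) ether of the target | C[Si](C)(C)Oc1ccc(-c2oc3cc(O[Si](C)(C)C)cc(/C=C/c4ccc5c(c4)[C@@H](c4cc(O[Si](C)(C)C)cc6c4[C@H](c4cc(O[Si](C)(C)C)cc(O[Si](C)(C)C)c4)[C@@H](c4ccc(O[Si](C)(C)C)cc4)O6)[C@H](c4ccc(O[Si](C)(C)C)cc4)O5)c3c2-c2cc(O[Si](C)(C)C)cc(O[Si](C)(C)C)c2)cc1 | intermediate
43 | CNP0135983.1 (ring A 2R,3R; ring B 2S,3S; E alkene) | Oc1ccc(-c2oc3cc(O)cc(/C=C/c4ccc5c(c4)[C@@H](c4cc(O)cc6c4[C@H](c4cc(O)cc(O)c4)[C@@H](c4ccc(O)cc4)O6)[C@H](c4ccc(O)cc4)O5)c3c2-c2cc(O)cc(O)c2)cc1 | target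

Total step count: 30.
Longest linear sequence: 17 steps (steps 10–18, 20, 21, 24–27, 29, 30; the branch through steps 1–3 and 6–9 is equally long).

Steps most likely to fail

First, step 29. The stereogenic ring A substituent sits next to the methide carbon and may steer the ylide to the wrong face. Facial selectivity would then be poor whenever reagent and substrate control oppose each other. The ylide may also decay, or the methide may be captured by adventitious water, before the two meet. The fallback uses known chemistry, sets out from 35 and comes back at 41. The free 2-OH of 35 is alkylated with bromide 4 (K2CO3, DMF) to the benzyl ether ketone F1. F1 is condensed with N2H4·H2O (AcOH, n-BuOH, heat) to the hydrazone F2, and MnO2 oxidises F2 to the diaryldiazomethane F3. A donor/donor rhodium carbene 1,5-C–H insertion with Rh2(PTAD)4 (dirhodium tetrakis[N-phthaloyl-adamantylglycinate], in the ligand enantiomer that sets 3S) then closes ring B as the cis-(2R,3S) isomer F4. A catalytic amount of CF3CO2H in CH2Cl2 at low temperature ionises O1–C2 reversibly and lets C2 settle trans to the untouched C3, which gives 41.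

Second, step 24. The cycloaddition may be slower than the thermal decay of the diene. The hot ynone may also isomerise through its acidic C3–H, with opening of ring A. The fallback keeps the same two ring bonds and the same diene but changes the activating group from aroyl to formyl. It sets out from 25 and comes back at 36. Compound 25 is lithiated (n-BuLi, THF, −78 °C) and formylated with DMF to the ynal F5, a smaller and more electron-poor dienophile. Diene 32 should add to F5 at lower temperature to give the cyclohexadiene cycloadduct F6, which NH4F in MeOH converts into the 2,4-dihydroxy-6-RA-benzaldehyde F7. Selective MOM protection of the 4-OH gives the 2-hydroxy-4-(methoxymethoxy)-6-RA-benzaldehyde F8. Separately, 5-bromoresorcinol and MOMCl give 1-bromo-3,5-bis(methoxymethoxy)benzene F9, and bromine–lithium exchange with n-BuLi turns this into 3,5-bis(methoxymethoxy)phenyllithium F10. Two equivalents of F10 add to F8 to give benzhydrol 36.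

Third, step 30. Exchange of the nine acetals may stay incomplete. The polar, air-sensitive nonaphenol may also be lost during its separation from the bipyridyl salts. The fallback changes both the cleavage chemistry and the way the product is isolated. It sets out from 41 and comes back at 43. The acetals are transferred to methanol with dilute HCl in MeOH–THF at or slightly above rt. The crude phenol is not purified but peracetylated (Ac2O, pyridine) to the nona-acetate F11, which is stable and can be chromatographed. Mild methanolysis (K2CO3, MeOH, 0 °C, under argon) then releases 43.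

Further compounds
F1 | step 29 | {2-[4-(methoxymethoxy)benzyloxy]-4-(methoxymethoxy)-6-RA-phenyl}[3,5-bis(methoxymethoxy)phenyl]methanone | COCOc1ccc(-c2oc3cc(OCOC)cc(/C=C/c4ccc5c(c4)[C@@H](c4cc(OCOC)cc(OCc6ccc(OCOC)cc6)c4C(=O)c4cc(OCOC)cc(OCOC)c4)[C@H](c4ccc(OCOC)cc4)O5)c3c2-c2cc(OCOC)cc(OCOC)c2)cc1
F2 | step 29 | hydrazone of F1 | COCOc1ccc(-c2oc3cc(OCOC)cc(/C=C/c4ccc5c(c4)[C@@H](c4cc(OCOC)cc(OCc6ccc(OCOC)cc6)c4C(=NN)c4cc(OCOC)cc(OCOC)c4)[C@H](c4ccc(OCOC)cc4)O5)c3c2-c2cc(OCOC)cc(OCOC)c2)cc1
F3 | step 29 | diaryldiazomethane from F2 | COCOc1ccc(-c2oc3cc(OCOC)cc(/C=C/c4ccc5c(c4)[C@@H](c4cc(OCOC)cc(OCc6ccc(OCOC)cc6)c4C(=[N+]=[N-])c4cc(OCOC)cc(OCOC)c4)[C@H](c4ccc(OCOC)cc4)O5)c3c2-c2cc(OCOC)cc(OCOC)c2)cc1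
F4 | step 29 | ring B cis-(2R,3S) isomer of 41 | COCOc1ccc(-c2oc3cc(OCOC)cc(/C=C/c4ccc5c(c4)[C@@H](c4cc(OCOC)cc6c4[C@H](c4cc(OCOC)cc(OCOC)c4)[C@H](c4ccc(OCOC)cc4)O6)[C@H](c4ccc(OCOC)cc4)O5)c3c2-c2cc(OCOC)cc(OCOC)c2)cc1
F5 | step 24 | 3-RA-prop-2-ynal | COCOc1ccc(-c2oc3cc(OCOC)cc(/C=C/c4ccc5c(c4)[C@@H](C#CC=O)[C@H](c4ccc(OCOC)cc4)O5)c3c2-c2cc(OCOC)cc(OCOC)c2)cc1
F6 | step 24 | 6-methoxy-2-RA-4,6-bis(trimethylsilyloxy)cyclohexa-1,4-diene-1-carbaldehyde | COCOc1ccc(-c2oc3cc(OCOC)cc(/C=C/c4ccc5c(c4)[C@@H](C4=C(C=O)C(OC)(O[Si](C)(C)C)C=C(O[Si](C)(C)C)C4)[C@H](c4ccc(OCOC)cc4)O5)c3c2-c2cc(OCOC)cc(OCOC)c2)cc1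
F7 | step 24 | 2,4-dihydroxy-6-RA-benzaldehyde | COCOc1ccc(-c2oc3cc(OCOC)cc(/C=C/c4ccc5c(c4)[C@@H](c4cc(O)cc(O)c4C=O)[C@H](c4ccc(OCOC)cc4)O5)c3c2-c2cc(OCOC)cc(OCOC)c2)cc1
F8 | step 24 | 2-hydroxy-4-(methoxymethoxy)-6-RA-benzaldehyde | COCOc1ccc(-c2oc3cc(OCOC)cc(/C=C/c4ccc5c(c4)[C@@H](c4cc(OCOC)cc(O)c4C=O)[C@H](c4ccc(OCOC)cc4)O5)c3c2-c2cc(OCOC)cc(OCOC)c2)cc1
F9 | step 24 | 1-bromo-3,5-bis(methoxymethoxy)benzene | COCOc1cc(Br)cc(OCOC)c1
F10 | step 24 | 3,5-bis(methoxymethoxy)phenyllithium | [Li]c1cc(OCOC)cc(OCOC)c1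
F11 | step 30 | nona-acetate of the target | CC(=O)Oc1ccc(-c2oc3cc(OC(C)=O)cc(/C=C/c4ccc5c(c4)[C@@H](c4cc(OC(C)=O)cc6c4[C@H](c4cc(OC(C)=O)cc(OC(C)=O)c4)[C@@H](c4ccc(OC(C)=O)cc4)O6)[C@H](c4ccc(OC(C)=O)cc4)O5)c3c2-c2cc(OC(C)=O)cc(OC(C)=O)c2)cc1
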